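**Retrosynthetic overview**

1. The target arises by one hydrogenation of a precursor that carries a vinyl group at C10 and exocyclic methylenes at C13 and C20. Ring E (appended lactone) comes from a C3 aldehyde and ethyl 2-(bromomethyl)acrylate, and the aldehyde comes from a tert-butyl ester that blocks C3.
2. Key disconnection: bonds C9a–C9 (ring B, azepine) and C9–C10 (ring C, the carbocycle C1/C9a/C9/C10/C11/C12) are made in one operation from a monocyclic pyrrole that carries an N-(CH2)4-acetal chain and a cis-lactone (ring D) with an allylsilane on C11.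
3. Enabling feature: C9 is bonded to the pyrrole α-carbon C9a, so a cation at C9 is a 1-azafulvenium ion fed by the N4 lone pair through ring A. C10 sits next to the O-bearing C11 and carries a two-carbon substituent, so it can be the γ-carbon of a C10=CH–CH2SiMe3 allylsilane whose leftover vinyl group is the masked ethyl group.
4. The cascade precursor comes from a pyrrol-3-ylboronic acid and a chiral γ-hydroxy ynoate (copper-catalysed hydroarylation/lactonisation, conjugate reduction for cis C11/C12, α-methylenation). The ynoate comes from a γ-silyl enal and methyl propiolate, with C11 set by the catalyst.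
5. Ring order: A (bought) → D → B and C together (key step) → E.

Key step: step 9

Remark: atoms carry the Stemona numbering (N4; pyrrole C1, C2, C3, C9a; azepine C5–C9; C10 bears ethyl, C11 the ring-D oxygen, C12–C14 complete ring D; C18–C21 form ring E), and the iodo acid, the bromo acetal, allyltrimethylsilane, crotonaldehyde, methyl propiolate and ethyl 2-(bromomethyl)acrylate are taken as catalogue compounds.

**Route**

Step 1
Reactants: 1 4-iodo-1H-pyrrole-2-carboxylic acid
Product: 2 tert-butyl 4-iodo-1H-pyrrole-2-carboxylate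
Conditions: Me2NCH(OtBu)2 (4 equiv), toluene, 80 °C
Reagents that add atoms: N,N-dimethylformamide di-tert-butyl acetal, CN(C)C(OC(C)(C)C)OC(C)(C)C
Why: Esterification of the acid by O-alkylation with the formamide acetal (tert-butyl ester formation under neutral conditions) installs the group that blocks C3 and that acid later removes; no stereocentre is formed.

Step 2
Reactants: 2 tert-butyl 4-iodo-1H-pyrrole-2-carboxylate; 3 2-(4-bromobutyl)-1,3-dioxolane
Product: 4 tert-butyl 1-[4-(1,3-dioxolan-2-yl)butyl]-4-iodo-1H-pyrrole-2-carboxylate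
Conditions: Cs2CO3, DMF, 50 °C
Reagents that add atoms: none
Why: SN2 N-alkylation of the caesium pyrrolide (the ester lowers the N–H pKa, so the pyrrolide forms with carbonate and alkylates at nitrogen); the dioxolane survives base and no stereocentre is formed.

Step 3
Reactants: 4 tert-butyl 1-[4-(1,3-dioxolan-2-yl)butyl]-4-iodo-1H-pyrrole-2-carboxylate
Product: 5 {5-(tert-butoxycarbonyl)-1-[4-(1,3-dioxolan-2-yl)butyl]-1H-pyrrol-3-yl}boronic acid
Conditions: Pd(OAc)2 (2 mol%), XPhos (4 mol%), B2(OH)4 (2 equiv), KOAc (3 equiv), EtOH, 80 °C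
Reagents that add atoms: tetrahydroxydiboron, OB(O)B(O)O
Why: Miyaura borylation with tetrahydroxydiboron converts the C–I bond into the boronic acid directly, and the tert-butyl ester and acetal tolerate the mild acetate base; no stereocentre is formed.

Step 4
Reactants: 6 allyltrimethylsilane; 7 (E)-but-2-enal
Product: 8 (E)-4-(trimethylsilyl)but-2-enal
Conditions: second-generation Grubbs catalyst (2 mol%), 7 in excess, CH2Cl2, 40 °C
Reagents that add atoms: none
Why: Olefin cross-metathesis of a terminal alkene with an excess of the enal (propene is lost) should give the (E)-enal, the thermodynamically preferred geometry; no stereocentre is formed.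

Step 5
Reactants: 8 (E)-4-(trimethylsilyl)but-2-enal; 9 methyl propiolate
Product: 10 methyl (4R,5E)-4-hydroxy-7-(trimethylsilyl)hept-5-en-2-ynoate
Conditions: Me2Zn (3 equiv), ProPhenol ligand (20 mol%; the enantiomer that directs attack to the Si face), Ph3P=O (40 mol%), toluene, 4 °C; aq NH4Cl
Reagents that add atoms: none
Why: Zinc–ProPhenol-catalysed enantioselective addition of the zinc alkynylide of methyl propiolate to an enal (Trost alkynylation), a substrate class this catalyst handles well, sets C11 as (R) by reagent-controlled Si-face attack.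

Step 6
Reactants: 5 {5-(tert-butoxycarbonyl)-1-[4-(1,3-dioxolan-2-yl)butyl]-1H-pyrrol-3-yl}boronic acid; 10 methyl (4R,5E)-4-hydroxy-7-(trimethylsilyl)hept-5-en-2-ynoate
Product: 12 tert-butyl 1-[4-(1,3-dioxolan-2-yl)butyl]-4-{(2R)-5-oxo-2-[(E)-3-(trimethylsilyl)prop-1-en-1-yl]-2,5-dihydrofuran-3-yl}-1H-pyrrole-2-carboxylate, via hydroxy enoate 11 (not isolated)
Conditions: CuOAc (5 mol%), MeOH, 25 °C
Reagents that add atoms: none
Why: Copper-catalysed hydroarylation of an ynoate with an arylboronic acid (transmetalation, syn-carbocupration with the aryl group going to the β-carbon C12, protonation by methanol) places the carbinol cis to the ester, so the (Z)-hydroxy enoate lactonises to the butenolide (ring D) under neutral conditions that leave C11 and the allylsilane untouched.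

Step 7
Reactants: 12 tert-butyl 1-[4-(1,3-dioxolan-2-yl)butyl]-4-{(2R)-5-oxo-2-[(E)-3-(trimethylsilyl)prop-1-en-1-yl]-2,5-dihydrofuran-3-yl}-1H-pyrrole-2-carboxylate
Product: 13 tert-butyl 1-[4-(1,3-dioxolan-2-yl)butyl]-4-{(2R,3S)-5-oxo-2-[(E)-3-(trimethylsilyl)prop-1-en-1-yl]oxolan-3-yl}-1H-pyrrole-2-carboxylate
Conditions: Cu(OAc)2 (5 mol%), 1,2-bis(diphenylphosphino)benzene (5 mol%), (EtO)2MeSiH (2 equiv), tBuOH (2 equiv), toluene, 0 to 23 °C
Reagents that add atoms: none
Why: Copper hydride conjugate reduction of the β-aryl butenolide delivers hydride to C12 on the face opposite the adjacent C11 propenyl group (1,2-induction on the flat five-membered ring), which should give the cis C11/C12 lactone after protonation of the copper enolate at C13 by tBuOH.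

Step 8
Reactants: 13 tert-butyl 1-[4-(1,3-dioxolan-2-yl)butyl]-4-{(2R,3S)-5-oxo-2-[(E)-3-(trimethylsilyl)prop-1-en-1-yl]oxolan-3-yl}-1H-pyrrole-2-carboxylate
Product: 16 tert-butyl 1-[4-(1,3-dioxolan-2-yl)butyl]-4-{(2R,3R)-4-methylidene-5-oxo-2-[(E)-3-(trimethylsilyl)prop-1-en-1-yl]oxolan-3-yl}-1H-pyrrole-2-carboxylate, via Mannich base 14 (not isolated), via methiodide 15 (not isolated)
Conditions: LiN(iPr)2, THF, −78 °C; CH2=NMe2+ I−, −78 to 0 °C; then MeI, MeOH, 23 °C; then aq NaHCO3, CH2Cl2
Reagents that add atoms: N,N-dimethylmethyleneiminium iodide (Eschenmoser's salt), C=[N+](C)C.[I-]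
Why: Enolate Mannich reaction with Eschenmoser's salt followed by quaternisation and E1cB elimination (the standard α-methylenation of lactones) installs the exocyclic methylene that later becomes the C13 methyl group; C11 and C12 are not enolisable and keep their configuration.

Step 9
Reactants: 16 tert-butyl 1-[4-(1,3-dioxolan-2-yl)butyl]-4-{(2R,3R)-4-methylidene-5-oxo-2-[(E)-3-(trimethylsilyl)prop-1-en-1-yl]oxolan-3-yl}-1H-pyrrole-2-carboxylate
Product: 19 tert-butyl ester of the ring A–D tetracycle (CO2tBu at C3; ethenyl at C10; methylidene at C13; 9R,10R,11R,12R), via C9 ether 17 (not isolated), via azafulvenium triflate 18 (not isolated)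
Conditions: Me3SiOTf (0.3 equiv), CH2Cl2 (0.005 M), −78 to −30 °C; then Et3N
Reagents that add atoms: none
Why: Proposed new method: Me3SiOTf opens the dioxolane to an oxocarbenium ion that the pyrrole attacks through C9a (Friedel–Crafts alkoxyalkylation, 7-exo-trig at the oxocarbenium carbon, ring B); the C9 ether 17 then ionises to the 1-azafulvenium ion 18 (N4 lone pair delocalised through C3=C2 and C1=C9a onto C9), and the allylsilane attacks C9 through its γ-carbon C10 with loss of Me3Si+ (intramolecular Hosomi–Sakurai closure of ring C, 6-endo at the C9=C9a bond of 18 with the allylsilane double bond exocyclic), which returns the catalyst. The closest known reaction types are the acid-mediated cyclisation of N-(ω,ω-dialkoxyalkyl)pyrroles, the substitution of pyrrol-2-yl carbinols and their ethers by allylsilanes through azafulvenium ions, and the aldehyde–heteroarene–nucleophile (Yonemitsu-type) condensation; their union in one flask with a seven-membered first closure is what is new. C9 and C10 are set together in a chair-like transition state in which the allylsilane chain is equatorial and antiperiplanar to C9=C9a, the azepine carbon C8 stays on the outer side of C9 (it is held cis to N4 in 18), the lactone bond C12–C13 is pseudo-equatorial and C11–O is axial, so that C10 adds to the face of C9 opposite the lactone and anti to the allylic C11–H, not anti to the electron-withdrawing C11–O bond; this should give H9/H10 trans and the vinyl group cis to the lactone oxygen, that is (9R,10R). Site selectivity of the first closure is secured by the ester at C3, which leaves C9a as the only free α-position, and by ring size (seven against eleven for direct attack of the allylsilane on the oxocarbenium ion); high dilution suppresses intermolecular pyrrole alkylation, and loss of a proton from 18 to the 8,9-alkene is reversible under the conditions. The ester also makes 18 more electrophilic, which helps the weakly nucleophilic allylsilane.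

Step 10
Reactants: 19 tert-butyl ester of the ring A–D tetracycle
Product: 22 ring A–D tetracycle 3-carbaldehyde (ethenyl at C10; methylidene at C13; 9R,10R,11R,12R), via carboxylic acid 20 (not isolated), via 3-unsubstituted pyrrole 21 (not isolated)
Conditions: CF3CO2H, 23 °C, 15 min; then HC(OEt)3, 0 °C; aq NaHCO3
Reagents that add atoms: triethyl orthoformate, CCOC(OCC)OCC; water, O
Why: Clezy-type decarboxylative formylation: CF3CO2H cleaves the tert-butyl ester and decarboxylates the pyrrole-2-carboxylic acid, and the freed α-position C3 (more reactive than the β-position C2) is formylated by the diethoxycarbenium ion from the orthoformate; the lactone, the exocyclic methylene and the vinyl group should survive the short exposure and no stereocentre changes.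

Step 11
Reactants: 22 ring A–D tetracycle 3-carbaldehyde; 23 ethyl 2-(bromomethyl)prop-2-enoate
Product: 25 13,20-bis(methylidene)-10-ethenyl precursor of the target (rings A–E; 9R,10R,11R,12R,18S), via hydroxy ester 24 (not isolated)
Conditions: CrCl2 (10 mol%), carbazole-based bis(oxazoline) ligand (12 mol%; the enantiomer that directs attack to the Si face), Mn (2 equiv), Me3SiCl (1.2 equiv), THF, 23 °C; then Bu4NF, THF, 0 °C
Reagents that add atoms: none
Why: Chromium-catalysed asymmetric Nozaki–Hiyama–Kishi-type 2-(alkoxycarbonyl)allylation of the aldehyde, in which the chiral ligand on chromium and not the remote substrate stereocentres controls Si-face attack and so sets C18 as (S); fluoride then frees the alkoxide, which closes ring E by 5-exo-trig acylation without acid that would ionise the pyrrolylic C18–O bond.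

Step 12
Reactants: 25 13,20-bis(methylidene)-10-ethenyl precursor
Product: 26 bisdehydroneotuberostemonine
Conditions: H2 (1 atm), Rh/Al2O3 (5 wt% Rh), EtOAc, 23 °C
Reagents that add atoms: none
Why: Heterogeneous catalytic hydrogenation adds H2 to the ring-D methylene from the convex face of the cis-fused lactone (the face of H11 and H12), which sets C13 as (S) with the methyl group cis to C1, and to the ring-E methylene from the face opposite the pyrrole on C18, which sets the cis C20 (S) methyl group, while the vinyl group becomes the ethyl group; rhodium on alumina is chosen to limit double-bond migration and C18–O hydrogenolysis.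

**Compound list**

1 | 4-iodo-1H-pyrrole-2-carboxylic acid | OC(=O)c1cc(I)c[nH]1 | starting material
2 | tert-butyl 4-iodo-1H-pyrrole-2-carboxylate | CC(C)(C)OC(=O)c1cc(I)c[nH]1 | intermediate
3 | 2-(4-bromobutyl)-1,3-dioxolane | BrCCCCC1OCCO1 | starting material
4 | tert-butyl 1-[4-(1,3-dioxolan-2-yl)butyl]-4-iodo-1H-pyrrole-2-carboxylate | CC(C)(C)OC(=O)c1cc(I)cn1CCCCC1OCCO1 | intermediate
5 | {5-(tert-butoxycarbonyl)-1-[4-(1,3-dioxolan-2-yl)butyl]-1H-pyrrol-3-yl}boronic acid | CC(C)(C)OC(=O)c1cc(B(O)O)cn1CCCCC1OCCO1 | intermediate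
6 | allyltrimethylsilane | C=CC[Si](C)(C)C | starting material
7 | (E)-but-2-enal (crotonaldehyde) | C/C=C/C=O | starting material
8 | (E)-4-(trimethylsilyl)but-2-enal | C[Si](C)(C)C/C=C/C=O | intermediate
9 | methyl propiolate | C#CC(=O)OC | starting material
10 | methyl (4R,5E)-4-hydroxy-7-(trimethylsilyl)hept-5-en-2-ynoate | C[Si](C)(C)C/C=C/[C@H](C#CC(=O)OC)O | intermediate
11 | methyl (2Z,4R,5E)-3-{5-(tert-butoxycarbonyl)-1-[4-(1,3-dioxolan-2-yl)butyl]-1H-pyrrol-3-yl}-4-hydroxy-7-(trimethylsilyl)hepta-2,5-dienoate (hydroxy enoate, not isolated) | COC(=O)/C=C(\[C@H](O)/C=C/C[Si](C)(C)C)c1cn(CCCCC2OCCO2)c(C(=O)OC(C)(C)C)c1 | intermediate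
12 | tert-butyl 1-[4-(1,3-dioxolan-2-yl)butyl]-4-{(2R)-5-oxo-2-[(E)-3-(trimethylsilyl)prop-1-en-1-yl]-2,5-dihydrofuran-3-yl}-1H-pyrrole-2-carboxylate | C[Si](C)(C)C/C=C/[C@H]1OC(=O)C=C1c1cn(CCCCC2OCCO2)c(C(=O)OC(C)(C)C)c1 | intermediate
13 | tert-butyl 1-[4-(1,3-dioxolan-2-yl)butyl]-4-{(2R,3S)-5-oxo-2-[(E)-3-(trimethylsilyl)prop-1-en-1-yl]oxolan-3-yl}-1H-pyrrole-2-carboxylate (cis-lactone) | C[Si](C)(C)C/C=C/[C@H]1OC(=O)C[C@H]1c1cn(CCCCC2OCCO2)c(C(=O)OC(C)(C)C)c1 | intermediate
14 | (2R,3S,4S)-4-[(dimethylamino)methyl] derivative of 13 (Mannich base, aminomethyl trans to the pyrrole, not isolated) | C[Si](C)(C)C/C=C/[C@H]1OC(=O)[C@H](CN(C)C)[C@H]1c1cn(CCCCC2OCCO2)c(C(=O)OC(C)(C)C)c1 | intermediate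
15 | trimethylammonium iodide of 14 (methiodide, not isolated) | C[Si](C)(C)C/C=C/[C@H]1OC(=O)[C@H](C[N+](C)(C)C)[C@H]1c1cn(CCCCC2OCCO2)c(C(=O)OC(C)(C)C)c1.[I-] | intermediate
16 | tert-butyl 1-[4-(1,3-dioxolan-2-yl)butyl]-4-{(2R,3R)-4-methylidene-5-oxo-2-[(E)-3-(trimethylsilyl)prop-1-en-1-yl]oxolan-3-yl}-1H-pyrrole-2-carboxylate (cascade precursor) | C[Si](C)(C)C/C=C/[C@H]1OC(=O)C(=C)[C@H]1c1cn(CCCCC2OCCO2)c(C(=O)OC(C)(C)C)c1 | intermediate
17 | tert-butyl 1-{(2R,3R)-4-methylidene-5-oxo-2-[(E)-3-(trimethylsilyl)prop-1-en-1-yl]oxolan-3-yl}-9-[2-(trimethylsilyloxy)ethoxy]-6,7,8,9-tetrahydro-5H-pyrrolo[1,2-a]azepine-3-carboxylate (C9 ether, both C9 epimers, not isolated) | C[Si](C)(C)C/C=C/[C@H]1OC(=O)C(=C)[C@H]1c1cc(C(=O)OC(C)(C)C)n2CCCCC(OCCO[Si](C)(C)C)c12 | intermediate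
18 | 1-azafulvenium triflate from 17 by loss of the C9 alkoxy group (C9=C9a and N4=C3 drawn, not isolated) | C[Si](C)(C)C/C=C/[C@H]1OC(=O)C(=C)[C@H]1C1=CC(C(=O)OC(C)(C)C)=[N+]2CCCCC=C12.[O-]S(=O)(=O)C(F)(F)F | intermediate
19 | tert-butyl ester of the ring A–D tetracycle: pyrrolo[1,2-a]azepine fused to the C1/C9a/C9–C12 carbocycle and the cis C11–O/C12–C13 γ-lactone; CO2tBu at C3, ethenyl at C10, methylidene at C13; (9R,10R,11R,12R) | C=C[C@H]1[C@H]2OC(=O)C(=C)[C@H]2c2cc(C(=O)OC(C)(C)C)n3c2[C@@H]1CCCC3 | intermediate
20 | 3-carboxylic acid corresponding to 19 (not isolated) | C=C[C@H]1[C@H]2OC(=O)C(=C)[C@H]2c2cc(C(=O)O)n3c2[C@@H]1CCCC3 | intermediate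
21 | 3-unsubstituted pyrrole corresponding to 19 (H at C3, not isolated) | C=C[C@H]1[C@H]2OC(=O)C(=C)[C@H]2c2ccn3c2[C@@H]1CCCC3 | intermediate
22 | 3-carbaldehyde of the ring A–D tetracycle; ethenyl at C10, methylidene at C13; (9R,10R,11R,12R) | C=C[C@H]1[C@H]2OC(=O)C(=C)[C@H]2c2cc(C=O)n3c2[C@@H]1CCCC3 | intermediate
23 | ethyl 2-(bromomethyl)prop-2-enoate | C=C(CBr)C(=O)OCC | starting material
24 | ethyl (4S)-4-hydroxy-2-methylidene-4-(ring A–D tetracycle-3-yl)butanoate (hydroxy ester, not isolated) | C=C[C@H]1[C@H]2OC(=O)C(=C)[C@H]2c2cc([C@@H](O)CC(=C)C(=O)OCC)n3c2[C@@H]1CCCC3 | intermediate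
25 | 13,20-bis(methylidene)-10-ethenyl precursor (rings A–E); (9R,10R,11R,12R,18S) | C=C[C@H]1[C@H]2OC(=O)C(=C)[C@H]2c2cc([C@@H]3CC(=C)C(=O)O3)n3c2[C@@H]1CCCC3 | intermediate
26 | bisdehydroneotuberostemonine; (9R,10R,11R,12S,13S,18S,20S) | CC[C@H]1[C@H]2OC(=O)[C@@H](C)[C@H]2c2cc([C@@H]3C[C@H](C)C(=O)O3)n3c2[C@@H]1CCCC3 | target

**Summary**

Total step count: 12. Longest linear sequence: 10 steps (steps 1, 2, 3, 6, 7, 8, 9, 10, 11, 12); the branch through steps 4 and 5 joins at step 6.

Steps most likely to fail:

Step 9 (Proposed new method). What may go wrong is intermolecular alkylation of the pyrrole by the oxocarbenium ion before the seven-membered closure, Lewis-acid ionisation of the allylic lactone C11–O bond with 1,4-loss of the silyl group, or poor facial selectivity in the second closure. The fallback uses only known reaction types and sets out from 16. The dioxolane is hydrolysed (pyridinium p-toluenesulfonate, wet acetone) to the aldehyde F1, and Pinnick oxidation (NaClO2, NaH2PO4, 2-methylbut-2-ene) gives the acid F2. Its acid chloride (1-chloro-N,N,2-trimethylprop-1-en-1-amine) closes ring B by intramolecular Friedel–Crafts acylation at C9a (SnCl4, −78 °C) to the azepin-9-one F3. Luche reduction (NaBH4, CeCl3·7H2O, MeOH) gives the carbinol F4, and BF3·OEt2 at −78 °C ionises F4 to 18 for the Sakurai closure, so ring B is secured before the cation is made. The sequence returns to the route at 19.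

Step 6. What may go wrong is protodeboronation of the electron-rich pyrrol-3-ylboronic acid and slow transmetalation to copper, so that the ynoate is not arylated. The fallback reverses the polarity of the aryl partner and sets out from 4 and 10, leaving out 5. A palladium-catalysed reductive hydroarylation (Pd(OAc)2, PPh3, HCO2H, Et3N, DMF, 40 °C) adds the aryl group from the iodide to C12 by syn-carbopalladation, formate reduces the vinylpalladium, and the same hydroxy enoate 11 lactonises. The temperature is kept low to limit ionisation of the allylic lactone by zerovalent palladium. The sequence returns at 12 and makes no new compound.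

Step 11. What may go wrong is poor facial selectivity at the remote C18 on a deactivated pyrrole aldehyde and ionisation of the pyrrolylic carbinol before it lactonises. The fallback sets C18 by reagent-controlled ketone reduction and sets out from 19. CF3CO2H gives 21 (through 20), and Friedel–Crafts acylation at C3 with itaconic anhydride (BF3·OEt2, CH2Cl2, 0 °C; attack at the non-conjugated carbonyl) gives the keto acid F5. Reduction with (−)-Ipc2BCl gives the (S)-hydroxy acid F6, which lactonises on work-up. The sequence returns at 25.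

Further compounds
F1 | step 9 | aldehyde from 16: tert-butyl 4-{(2R,3R)-4-methylidene-5-oxo-2-[(E)-3-(trimethylsilyl)prop-1-en-1-yl]oxolan-3-yl}-1-(5-oxopentyl)-1H-pyrrole-2-carboxylate | C[Si](C)(C)C/C=C/[C@H]1OC(=O)C(=C)[C@H]1c1cn(CCCCC=O)c(C(=O)OC(C)(C)C)c1
F2 | step 9 | acid: 5-{2-(tert-butoxycarbonyl)-4-[(2R,3R)-4-methylidene-5-oxo-2-[(E)-3-(trimethylsilyl)prop-1-en-1-yl]oxolan-3-yl]-1H-pyrrol-1-yl}pentanoic acid | C[Si](C)(C)C/C=C/[C@H]1OC(=O)C(=C)[C@H]1c1cn(CCCCC(=O)O)c(C(=O)OC(C)(C)C)c1
F3 | step 9 | azepin-9-one: tert-butyl 1-{(2R,3R)-4-methylidene-5-oxo-2-[(E)-3-(trimethylsilyl)prop-1-en-1-yl]oxolan-3-yl}-9-oxo-6,7,8,9-tetrahydro-5H-pyrrolo[1,2-a]azepine-3-carboxylate | C[Si](C)(C)C/C=C/[C@H]1OC(=O)C(=C)[C@H]1c1cc(C(=O)OC(C)(C)C)n2CCCCC(=O)c12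
F4 | step 9 | carbinol: 9-hydroxy analogue of F3 (both C9 epimers ionise to 18) | C[Si](C)(C)C/C=C/[C@H]1OC(=O)C(=C)[C@H]1c1cc(C(=O)OC(C)(C)C)n2CCCCC(O)c12
F0 | step 6 | none | none
F5 | step 11 | keto acid: 2-methylidene-4-oxo-4-(ring A–D tetracycle-3-yl)butanoic acid | C=C[C@H]1[C@H]2OC(=O)C(=C)[C@H]2c2cc(C(=O)CC(=C)C(=O)O)n3c2[C@@H]1CCCC3
F6 | step 11 | hydroxy acid: (4S)-4-hydroxy-2-methylidene-4-(ring A–D tetracycle-3-yl)butanoic acid | C=C[C@H]1[C@H]2OC(=O)C(=C)[C@H]2c2cc([C@@H](O)CC(=C)C(=O)O)n3c2[C@@H]1CCCC3
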